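**Retrosynthetic overview**

- The O7–prenyl ether is cut last. The prenyl alkene would compete for a carbene, so the 7-oxygen is carried as a TBS ether up to the final step.
- Key disconnection: C3 of the pyranone ring (ring C) is a single sp2 carbon held only by C2 (the O1-bound CH) and C4 (the carbonyl), and it carries the whole 3,4-dimethoxyphenyl ring (ring B). Removing this carbon together with ring B as an aryl(chloro)carbene contracts ring C to the furan of a 3-siloxybenzofuran. The carbon re-enters at the C2=C3 enol ether bond of that furan, forming the chromone C2–C3 and C3–C4 bonds.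
- The carbene source is the 3-aryl-3-chlorodiazirine, made from 3,4-dimethoxybenzonitrile through the amidine and a Graham oxidation. The enol silane comes from double O-silylation of 6-hydroxybenzofuran-3(2H)-one.
- Ring order: rings A and B and the five-membered oxygen ring are bought. Ring C is formed in the key step by one-carbon expansion of the furan.

Key step: step 4

Remark: the diazirine with the donor-substituted aryl group is assumed to be too labile for neat storage; it is treated as the isolated product of step 3 in the form of a cold, assayed pentane solution.

**Route**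

Step 1
Reactants: 1 6-hydroxy-1-benzofuran-3(2H)-one
Product: 3 3,6-bis(tert-butyldimethylsilyloxy)-1-benzofuran, via mono-TBS ketone 2 (not isolated)
Conditions: TBSOTf (2.3 equiv), Et3N (3 equiv), CH2Cl2, 0 °C → rt; pentane extraction, short plug of Et3N-deactivated silica
Reagents that add atoms: tert-butyldimethylsilyl trifluoromethanesulfonate, CC(C)(C)[Si](C)(C)OS(=O)(=O)C(F)(F)F
Why: The silyl triflate with amine base should silylate the phenol at once and then trap the ketone as its silyl enol ether by soft enolisation, which is driven here by the gain of furan aromaticity, so only the O-silylated tautomer is expected.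

Step 2
Reactants: 4 3,4-dimethoxybenzonitrile
Product: 6 3,4-dimethoxybenzamidine hydrochloride, via lithium N,N'-bis(trimethylsilyl)amidinate 5 (not isolated)
Conditions: LiN(SiMe3)2 (1.2 equiv), THF, 0 °C → rt; then HCl in EtOH, 0 °C; trituration with Et2O
Reagents that add atoms: lithium bis(trimethylsilyl)amide, [Li+].C[Si](C)(C)[N-][Si](C)(C)C; hydrogen chloride, Cl
Why: Addition of the silylamide nitrogen to the nitrile carbon followed by a 1,3-silyl shift gives the bis-silyl amidinate, and acidic ethanolysis should strip both silyl groups to leave the amidinium chloride (standard nitrile-to-amidine conversion), the methoxy groups being inert.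

Step 3
Reactants: 6 3,4-dimethoxybenzamidine hydrochloride
Product: 8 3-chloro-3-(3,4-dimethoxyphenyl)-3H-diazirine, via N,N'-dichloroamidine 7 (not isolated)
Conditions: aq NaOCl (excess, saturated with NaCl), LiCl, DMSO/pentane, 0 °C → rt; pentane layer washed, dried cold, assayed and kept at −20 °C
Reagents that add atoms: sodium hypochlorite, [Na+].[O-]Cl; lithium chloride, [Li+].[Cl-]
Why: Graham oxidation: hypochlorite chlorinates both amidine nitrogens, base closes the N–N bond with loss of chloride, and chloride from the salt-rich medium returns at carbon to give the 3-chloro-3H-diazirine, which should be drawn into the pentane layer away from the oxidant as it forms.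

Step 4
Reactants: 3 3,6-bis(tert-butyldimethylsilyloxy)-1-benzofuran; 8 3-chloro-3-(3,4-dimethoxyphenyl)-3H-diazirine
Product: 12 7-(tert-butyldimethylsilyloxy)-3-(3,4-dimethoxyphenyl)-4H-chromen-4-one, via arylchlorocarbene 9 (not isolated), via chlorocyclopropane 10 (not isolated), via siloxychromenylium chloride 11 (not isolated)
Conditions: 8 (2.5 equiv, pentane solution added in portions), Na2CO3 (solid buffer), 4 Å MS, MeCN/ClCH2CH2Cl, 40 °C, argon
Reagents that add atoms: none
Why: Proposed new method: gentle thermolysis of 8 expels N2 and should give the singlet arylchlorocarbene 9, which adds in a [2+1] cycloaddition to the O1–C2=C3–OSi enol ether bond of 3 to give the chlorocyclopropane 10. Ionisation of the benzylic C–Cl bond, pushed by the lone pairs on O1 and on the siloxy oxygen, is coupled to disrotatory two-electron electrocyclic opening of the old C2–C3 bond, so the six-membered ring C is closed by one-carbon ring expansion of the furan (new chromone C2–C3 and C3–C4 bonds) and the aromatic 4-siloxychromenylium chloride 11 results. Chloride then removes the silyl group from the oxonium-type oxygen as TBSCl to leave chromone 12, while the phenolic silyl ether, which is not activated in this way, should stay on. The closest known reaction types are the carbon-atom insertion of aryl chlorodiazirines into indoles and pyrroles (Ciamician–Dennstedt type) and the dihalocarbene ring expansion of cyclic silyl enol ethers to 2-haloenones; a heteroaromatic 3-siloxyfuran has not been used in this way. No stereocentre remains in 12, and the transient ones of 10 should not matter, because the veratryl group and the two oxygen donors allow ionisation of either chloride epimer (a purely concerted opening would need chloride endo). The step needs site selectivity for C2=C3 over the benzo ring, which the two oxygen donors on that bond secure, and the position of insertion is fixed because only the old C2–C3 bond of the cyclopropane can open to a doubly oxygen-stabilised cation.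

Step 5
Reactants: 12 7-(tert-butyldimethylsilyloxy)-3-(3,4-dimethoxyphenyl)-4H-chromen-4-one; 13 prenyl bromide (1-bromo-3-methylbut-2-ene)
Product: 15 7-prenyloxy-3',4'-dimethoxyisoflavone, via cesium phenoxide 14 (not isolated)
Conditions: CsF (2 equiv), 13 (1.3 equiv), DMF, rt
Reagents that add atoms: none
Why: Fluoride cleaves the aryl silyl ether (strong Si–F bond) and the bare cesium phenoxide should be O-alkylated at the primary allylic bromide by SN2 (Williamson ether synthesis), while the chromone, the methoxy groups and the prenyl alkene are untouched under these anhydrous, non-acidic conditions.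

**Compound list**

1 | 6-hydroxy-1-benzofuran-3(2H)-one | O=C1COc2cc(O)ccc21 | starting material
2 | 6-(tert-butyldimethylsilyloxy)-1-benzofuran-3(2H)-one | CC(C)(C)[Si](C)(C)Oc1ccc2c(c1)OCC2=O | intermediate
3 | 3,6-bis(tert-butyldimethylsilyloxy)-1-benzofuran | CC(C)(C)[Si](C)(C)Oc1ccc2c(O[Si](C)(C)C(C)(C)C)coc2c1 | intermediate
4 | 3,4-dimethoxybenzonitrile | COc1ccc(C#N)cc1OC | starting material
5 | lithium N,N'-bis(trimethylsilyl)-3,4-dimethoxybenzamidinate | COc1ccc(C(=N[Si](C)(C)C)[N-][Si](C)(C)C)cc1OC.[Li+] | intermediate
6 | 3,4-dimethoxybenzamidine hydrochloride (amidinium chloride) | COc1ccc(C(N)=[NH2+])cc1OC.[Cl-] | intermediate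
7 | N,N'-dichloro-3,4-dimethoxybenzamidine | COc1ccc(C(=NCl)NCl)cc1OC | intermediate
8 | 3-chloro-3-(3,4-dimethoxyphenyl)-3H-diazirine | COc1ccc(C2(Cl)N=N2)cc1OC | intermediate
9 | chloro(3,4-dimethoxyphenyl)carbene | COc1ccc([C]Cl)cc1OC | intermediate
10 | 4,6b-bis(tert-butyldimethylsilyloxy)-1-chloro-1-(3,4-dimethoxyphenyl)-1a,6b-dihydro-1H-cyclopropa[b][1]benzofuran (racemic, both epimers at the chlorine-bearing carbon) | CC(C)(C)[Si](C)(C)Oc1ccc2c(c1)OC1C(Cl)(c3ccc(OC)c(OC)c3)C21O[Si](C)(C)C(C)(C)C | intermediate
11 | 4,7-bis(tert-butyldimethylsilyloxy)-3-(3,4-dimethoxyphenyl)chromenylium chloride | COc1ccc(-c2c[o+]c3cc(O[Si](C)(C)C(C)(C)C)ccc3c2O[Si](C)(C)C(C)(C)C)cc1OC.[Cl-] | intermediate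
12 | 7-(tert-butyldimethylsilyloxy)-3-(3,4-dimethoxyphenyl)-4H-chromen-4-one | COc1ccc(-c2coc3cc(O[Si](C)(C)C(C)(C)C)ccc3c2=O)cc1OC | intermediate
13 | prenyl bromide (1-bromo-3-methylbut-2-ene) | CC(C)=CCBr | starting material
14 | cesium 3-(3,4-dimethoxyphenyl)-4-oxo-4H-chromen-7-olate | COc1ccc(-c2coc3cc([O-])ccc3c2=O)cc1OC.[Cs+] | intermediate
15 | 7-prenyloxy-3',4'-dimethoxyisoflavone, i.e. 3-(3,4-dimethoxyphenyl)-7-(3-methylbut-2-enyloxy)-4H-chromen-4-one | COc1ccc(-c2coc3cc(OCC=C(C)C)ccc3c2=O)cc1OC | target

**Step count**

Total steps: 5. Longest linear sequence: 4 steps (4 → 6 → 8 → 12 → 15; steps 2, 3, 4, 5). The branch from 1 joins at step 4.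

**Steps most likely to fail, with fallbacks**

1. Step 4 (carbene insertion). The donor-stabilised carbene is a weak electrophile, so dimerisation or reaction with its own diazirine may outrun cyclopropanation. The enol silane may also be hydrolysed by adventitious acid before it is intercepted, and excess carbene may attack the product.
Fallback (known chemistry; sets out from prenyl bromide 13 and comes back to the route at the target 15): ring C is built by the established 3-iodochromone route. Purchased 2,4-dihydroxyacetophenone is alkylated at the non-chelated 4-hydroxyl with 13 (K2CO3, acetone, reflux) to give 1-[2-hydroxy-4-(3-methylbut-2-enyloxy)phenyl]ethanone F1. Condensation with N,N-dimethylformamide dimethyl acetal (toluene, 90 °C) should give the enaminone (E)-3-(dimethylamino)-1-[2-hydroxy-4-(3-methylbut-2-enyloxy)phenyl]prop-2-en-1-one F2. One equivalent of iodine with pyridine in CHCl3 (0 °C → rt) iodinates the enamine carbon and closes the pyranone with loss of dimethylamine to 3-iodo-7-(3-methylbut-2-enyloxy)-4H-chromen-4-one F3; the enaminone is far more nucleophilic than the trisubstituted alkene, so the prenyl group should survive in the aprotic medium. Suzuki–Miyaura coupling of F3 with (3,4-dimethoxyphenyl)boronic acid (Pd(PPh3)4, Na2CO3, DME/H2O, 80 °C) should then give 15.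

2. Step 3 (Graham oxidation). Hypochlorite may chlorinate the electron-rich dimethoxyarene ring, and the donor-substituted diazirine may lose nitrogen or ionise during washing and handling, so that too little active reagent reaches step 4.
Fallback (sets out from 3 and comes back to the route at 12): the inserted carbon is brought in as a bromine-bearing carbon and ring B is attached afterwards by cross-coupling. Dibromocarbene (CHBr3, KOtBu, pentane, −20 °C → rt) should insert into C2=C3 of 3 by the classical dihalocarbene ring expansion of a cyclic silyl enol ether, with loss of TBSBr, to give 3-bromo-7-(tert-butyldimethylsilyloxy)-4H-chromen-4-one F4. Suzuki–Miyaura coupling of F4 with (3,4-dimethoxyphenyl)boronic acid (PdCl2(dppf), anhydrous K3PO4, dioxane, 80 °C) should then give 12, and step 5 follows unchanged.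

3. Step 1 (double silylation). The enol silane may hydrolyse back to the ketone during isolation, and the benzofuranone may self-condense under the amine base before it is trapped.
Fallback (sets out from 1 and comes back to the route at 3): the two silylations are separated and the enolisation is changed from soft to hard. TBSCl and imidazole in DMF should silylate only the phenol, and ketone 2 is now isolated and purified. Deprotonation with LiN(SiMe3)2 in THF at −78 °C gives lithium 6-(tert-butyldimethylsilyloxy)-1-benzofuran-3-olate F5, which is O-silylated with TBSCl (THF/DMPU, −78 °C → rt). Evaporation and extraction into pentane away from the lithium salt should deliver 3 without contact with water or silica.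

**Further compounds**

F1 | step 4 | 1-[2-hydroxy-4-(3-methylbut-2-enyloxy)phenyl]ethanone | CC(=O)c1ccc(OCC=C(C)C)cc1O
F2 | step 4 | (E)-3-(dimethylamino)-1-[2-hydroxy-4-(3-methylbut-2-enyloxy)phenyl]prop-2-en-1-one | CN(C)/C=C/C(=O)c1ccc(OCC=C(C)C)cc1O
F3 | step 4 | 3-iodo-7-(3-methylbut-2-enyloxy)-4H-chromen-4-one | CC(C)=CCOc1ccc2c(c1)occ(I)c2=O
F4 | step 3 | 3-bromo-7-(tert-butyldimethylsilyloxy)-4H-chromen-4-one | CC(C)(C)[Si](C)(C)Oc1ccc2c(c1)occ(Br)c2=O
F5 | step 1 | lithium 6-(tert-butyldimethylsilyloxy)-1-benzofuran-3-olate | CC(C)(C)[Si](C)(C)Oc1ccc2c([O-])coc2c1.[Li+]
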